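**Plan**

- Retrosynthesis: the pyranone ring is opened at C4–C4a (acyl–arene bond), then the benzylic aryl ether O1–C2 is cut, then the prenyl group is removed from C8 of the phloroglucinol ring. C3 and C4 come from Meldrum's acid and ring B from vanillic acid.
- Forward: ring A is made as a 2-prenylphloroglucinol bis-silyl ether with one free hydroxyl, ring B as an allyl (R)-3-aryl-3-hydroxypropanoate. They are joined at O1–C2, the acid is freed, ring C is closed at C4a, and two deprotections follow.
- Enabling feature: on ring A the two carbons ortho to O1 are C4a and C8. C8 already carries the prenyl group, so an acyl chain tethered through O1–C2–C3 can only close onto C4a, which is also ortho to O5 and para to O7.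
- Stereochemistry: C2 is the only stereocentre. Ru/(R,R)-TsDPEN transfer hydrogenation sets the (R)-carbinol, the Mitsunobu etherification inverts it to (S), and the 4'-acetate guards it against ionisation until the last step.

Key step: step 9

Assumption: vanillic acid, Meldrum's acid, allyl alcohol and RuCl[(R,R)-TsDPEN](p-cymene) are bought; flavanone numbering (O1, C2, C3, C4, C4a, C5–C8, C8a) is used for all intermediates, TBS = tert-butyldimethylsilyl, prenyl = 3-methylbut-2-en-1-yl.

**Route**

Step 1
Reactants: 1 phloroglucinol; 2 prenyl bromide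
Product: 3 2-prenylphloroglucinol [2-(3-methylbut-2-en-1-yl)benzene-1,3,5-triol]
Conditions: DBU (1 equiv), THF, 0 °C → rt; 1 in excess (3 equiv)
Reagents that add atoms: none
Why: C-alkylation of the ambident phloroglucinol anion by an allylic bromide (Friedel–Crafts-type C-prenylation) is a known entry to the mono-C-prenyl triol, and the excess of the symmetric triol should hold back double prenylation.

Step 2
Reactants: 3 2-prenylphloroglucinol
Product: 4 3,5-bis(tert-butyldimethylsilyloxy)-2-(3-methylbut-2-en-1-yl)phenol
Conditions: TBSCl (2.05 equiv), imidazole, CH2Cl2, −20 → 0 °C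
Reagents that add atoms: tert-butyldimethylsilyl chloride, CC(C)(C)[Si](C)(C)Cl
Why: Imidazole-promoted silyl ether formation should take the unhindered hydroxyl para to the prenyl group first and then one of the two equivalent hydroxyls beside it, while the last hydroxyl, next to a prenyl group now buttressed by a silyl ether, reacts more slowly, so the wanted bis-silyl ether should dominate and be separable from mono- and tris-silylated material.

Step 3
Reactants: 5 vanillic acid
Product: 6 4-acetoxy-3-methoxybenzoic acid
Conditions: Ac2O, pyridine, rt; then H2O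
Reagents that add atoms: acetic anhydride, CC(=O)OC(C)=O
Why: Pyridine-promoted O-acetylation of the phenol is routine, and any mixed anhydride formed at the carboxyl group is hydrolysed in the aqueous work-up.

Step 4
Reactants: 6 4-acetoxy-3-methoxybenzoic acid; 7 Meldrum's acid
Product: 9 5-[(4-acetoxy-3-methoxyphenyl)(hydroxy)methylidene]-2,2-dimethyl-1,3-dioxane-4,6-dione, via acid chloride 8 (not isolated)
Conditions: (COCl)2, cat. DMF, CH2Cl2, 0 °C → rt, evaporate; then 7, pyridine, CH2Cl2, 0 °C → rt
Reagents that add atoms: none
Why: Acid chloride formation followed by C-acylation of Meldrum's acid is the standard opening of the Meldrum's acid route to β-keto esters, and pyridine at 0 °C should leave the aryl acetate alone.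

Step 5
Reactants: 9 acyl Meldrum's acid
Product: 11 allyl 3-(4-acetoxy-3-methoxyphenyl)-3-oxopropanoate, via acylketene 10 (not isolated)
Conditions: allyl alcohol (3 equiv), toluene, 90 °C
Reagents that add atoms: allyl alcohol, C=CCO
Why: Thermolysis of an acyl Meldrum's acid releases acetone and CO2 to give an acylketene that is trapped by the alcohol (acylketene alcoholysis), a neutral β-keto ester synthesis that should spare the aryl acetate.

Step 6
Reactants: 11 allyl 3-(4-acetoxy-3-methoxyphenyl)-3-oxopropanoate
Product: 12 allyl (3R)-3-(4-acetoxy-3-methoxyphenyl)-3-hydroxypropanoate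
Conditions: RuCl[(R,R)-TsDPEN](p-cymene) (1 mol %), HCO2H/Et3N (5:2), EtOAc, 30 °C
Reagents that add atoms: none
Why: In this Noyori–Ikariya asymmetric transfer hydrogenation the (R,R)-TsDPEN–Ru hydride should deliver hydride to the Si face of the aryl ketone, the aryl ring being held by its CH/π contact with the η6-arene (the mirror image of the (S,S)-catalyst/acetophenone case), which gives the (R)-carbinol without touching the allyl alkene or the aryl acetate.

Step 7
Reactants: 12 allyl (3R)-3-(4-acetoxy-3-methoxyphenyl)-3-hydroxypropanoate; 4 3,5-bis(tert-butyldimethylsilyloxy)-2-(3-methylbut-2-en-1-yl)phenol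
Product: 13 allyl (3S)-3-(4-acetoxy-3-methoxyphenyl)-3-[3,5-bis(tert-butyldimethylsilyloxy)-2-(3-methylbut-2-en-1-yl)phenoxy]propanoate
Conditions: PPh3, DIAD, toluene, 0 °C → rt
Reagents that add atoms: none
Why: In the Mitsunobu etherification the phenol displaces the alkoxyphosphonium group in an SN2 step with inversion, turning the (R)-carbinol into the (S)-aryl ether, and the 4-acetoxy group should keep the benzylic carbon from ionising so that the inversion stays clean.

Step 8
Reactants: 13 allyl (3S)-ether ester
Product: 14 (3S)-3-(4-acetoxy-3-methoxyphenyl)-3-[3,5-bis(tert-butyldimethylsilyloxy)-2-(3-methylbut-2-en-1-yl)phenoxy]propanoic acid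
Conditions: Pd(PPh3)4 (5 mol %), N-methylaniline (2 equiv), THF, rt
Reagents that add atoms: none
Why: Tsuji–Trost deallylation ionises the allyl ester to a π-allyl palladium complex that is captured by N-methylaniline, a scavenger too weakly nucleophilic to aminolyse the aryl acetate, under neutral conditions in which the silyl ethers hold and base-induced loss of the β-aryloxy group cannot occur.

Step 9
Reactants: 14 (3S)-3-aryl-3-aryloxypropanoic acid
Product: 16 4-[(2S)-5,7-bis(tert-butyldimethylsilyloxy)-8-(3-methylbut-2-en-1-yl)-4-oxochroman-2-yl]-2-methoxyphenyl acetate, via mixed anhydride 15 (not isolated)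
Conditions: TFAA (1.5 equiv), CH2Cl2, −20 → 0 °C; cold aq. NaHCO3 quench
Reagents that add atoms: none
Why: TFAA converts the acid into the acyl trifluoroacetate 15, whose activated carbonyl (or the acylium ion derived from it) is attacked by the ring carbon that becomes C4a, and loss of a proton restores the aromatic ring, an intramolecular Friedel–Crafts acylation that forms C4–C4a. The closest known reaction type is the TFAA-mediated cyclisation of 3-aryloxypropanoic acids to chroman-4-ones, including 3-aryl-3-aryloxy acids to flavanones. The pyranone ring closes in a 6-exo-trig mode, the arene carbon adding to a carbonyl whose C=O bond lies outside the new ring. No stereocentre is created; C2 is carried over from step 7 and should be kept because the 4'-acetoxy group makes the benzylic C2–O1 bond reluctant to ionise in the cold, weakly acidic medium. The selectivity required is acylation at C4a alone, and the substrate provides it: of the two carbons ortho to O1 one bears the prenyl group (future C8), the other is activated by the ortho ether oxygen, an ortho silyloxy and a para silyloxy group, and the carbon between the two silyloxy groups is out of reach of the three-atom tether. The electron-rich ring should react without a Lewis acid and below 0 °C, which spares the prenyl alkene and the aryl silyl ethers.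

Step 10
Reactants: 16 protected flavanone
Product: 17 4-[(2S)-5,7-dihydroxy-8-(3-methylbut-2-en-1-yl)-4-oxochroman-2-yl]-2-methoxyphenyl acetate
Conditions: TBAF/AcOH (1:1, 2.5 equiv), THF, 0 °C
Reagents that add atoms: none
Why: Fluoride-mediated cleavage of aryl silyl ethers is fast, and buffering TBAF with acetic acid keeps the medium near neutral so that the flavanone is not opened to the chalcone (which would racemise C2) and the aryl acetate stays in place.

Step 11
Reactants: 17 4'-O-acetyl flavanone
Product: 18 (2S)-5,7-dihydroxy-2-(4-hydroxy-3-methoxyphenyl)-8-(3-methylbut-2-en-1-yl)chroman-4-one (CNP0266453.1)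
Conditions: HCl (0.1 M) in MeOH, 0 °C → rt
Reagents that add atoms: none
Why: Acid-catalysed transesterification (methanolysis) of the aryl acetate should proceed at room temperature under conditions in which flavanones are configurationally stable and which are too mild to cyclise the prenyl group onto the 7-hydroxyl.

**Compound list**

1 | phloroglucinol | Oc1cc(O)cc(O)c1 | starting material
2 | prenyl bromide (1-bromo-3-methylbut-2-ene) | CC(C)=CCBr | starting material
3 | 2-prenylphloroglucinol | CC(C)=CCc1c(O)cc(O)cc1O | intermediate
4 | 3,5-bis(tert-butyldimethylsilyloxy)-2-(3-methylbut-2-en-1-yl)phenol | CC(C)=CCc1c(O)cc(O[Si](C)(C)C(C)(C)C)cc1O[Si](C)(C)C(C)(C)C | intermediate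
5 | vanillic acid | COc1cc(C(=O)O)ccc1O | starting material
6 | 4-acetoxy-3-methoxybenzoic acid | COc1cc(C(=O)O)ccc1OC(C)=O | intermediate
7 | Meldrum's acid | CC1(C)OC(=O)CC(=O)O1 | starting material
8 | 4-acetoxy-3-methoxybenzoyl chloride | COc1cc(C(=O)Cl)ccc1OC(C)=O | intermediate
9 | 5-[(4-acetoxy-3-methoxyphenyl)(hydroxy)methylidene]-2,2-dimethyl-1,3-dioxane-4,6-dione | COc1cc(C(O)=C2C(=O)OC(C)(C)OC2=O)ccc1OC(C)=O | intermediate
10 | (4-acetoxy-3-methoxybenzoyl)ketene | COc1cc(C(=O)C=C=O)ccc1OC(C)=O | intermediate
11 | allyl 3-(4-acetoxy-3-methoxyphenyl)-3-oxopropanoate | COc1cc(C(=O)CC(=O)OCC=C)ccc1OC(C)=O | intermediate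
12 | allyl (3R)-3-(4-acetoxy-3-methoxyphenyl)-3-hydroxypropanoate | COc1cc([C@H](O)CC(=O)OCC=C)ccc1OC(C)=O | intermediate
13 | allyl (3S)-3-(4-acetoxy-3-methoxyphenyl)-3-[3,5-bis(tert-butyldimethylsilyloxy)-2-(3-methylbut-2-en-1-yl)phenoxy]propanoate | COc1cc([C@@H](Oc2cc(O[Si](C)(C)C(C)(C)C)cc(O[Si](C)(C)C(C)(C)C)c2CC=C(C)C)CC(=O)OCC=C)ccc1OC(C)=O | intermediate
14 | (3S)-3-(4-acetoxy-3-methoxyphenyl)-3-[3,5-bis(tert-butyldimethylsilyloxy)-2-(3-methylbut-2-en-1-yl)phenoxy]propanoic acid | COc1cc([C@@H](Oc2cc(O[Si](C)(C)C(C)(C)C)cc(O[Si](C)(C)C(C)(C)C)c2CC=C(C)C)CC(=O)O)ccc1OC(C)=O | intermediate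
15 | mixed anhydride of 14 with trifluoroacetic acid | COc1cc([C@@H](Oc2cc(O[Si](C)(C)C(C)(C)C)cc(O[Si](C)(C)C(C)(C)C)c2CC=C(C)C)CC(=O)OC(=O)C(F)(F)F)ccc1OC(C)=O | intermediate
16 | 4-[(2S)-5,7-bis(tert-butyldimethylsilyloxy)-8-(3-methylbut-2-en-1-yl)-4-oxochroman-2-yl]-2-methoxyphenyl acetate | COc1cc([C@@H]2CC(=O)c3c(O[Si](C)(C)C(C)(C)C)cc(O[Si](C)(C)C(C)(C)C)c(CC=C(C)C)c3O2)ccc1OC(C)=O | intermediate
17 | 4-[(2S)-5,7-dihydroxy-8-(3-methylbut-2-en-1-yl)-4-oxochroman-2-yl]-2-methoxyphenyl acetate | COc1cc([C@@H]2CC(=O)c3c(O)cc(O)c(CC=C(C)C)c3O2)ccc1OC(C)=O | intermediate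
18 | (2S)-5,7-dihydroxy-2-(4-hydroxy-3-methoxyphenyl)-8-(3-methylbut-2-en-1-yl)chroman-4-one | COc1cc([C@@H]2CC(=O)c3c(O)cc(O)c(CC=C(C)C)c3O2)ccc1O | target

**Count and risks**

Total step count: 11. Longest linear sequence: 9 steps (5 → 18, steps 3–11); the ring A branch (steps 1–2) joins at step 7.

Steps most likely to fail:

Step 9. The trifluoroacetic acid set free may ionise the benzylic C2–O1 bond, leading to loss of configuration or elimination. The ring may also be trifluoroacetylated intermolecularly, or the silyl ether next to the new ketone may be lost. The fallback sets out from 14 and replaces protic mixed-anhydride activation by a neutral, isolable acyl halide. 1-Chloro-N,N,2-trimethylprop-1-en-1-amine (Ghosez's reagent) in CH2Cl2 at 0 °C should give (3S)-3-(4-acetoxy-3-methoxyphenyl)-3-[3,5-bis(tert-butyldimethylsilyloxy)-2-(3-methylbut-2-en-1-yl)phenoxy]propanoyl chloride F1. This is ionised with AgOTf at −78 °C in the presence of 2,6-di-tert-butyl-4-methylpyridine, so that the acyl triflate acylates C4a with no free acid present. The fallback returns to the route at 16.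

Step 7. The activated alcohol may eliminate to the cinnamate, part of the material may react through a benzylic cation with erosion of configuration, or the ortho-substituted phenol may couple sluggishly. The fallback sets out from 12 and forms O1–C2 by opening a β-lactone. Pd(PPh3)4/N-methylaniline removes the allyl group to give (3R)-3-(4-acetoxy-3-methoxyphenyl)-3-hydroxypropanoic acid F2. Carboxyl activation with benzenesulfonyl chloride in pyridine at 0 °C closes it with retention to (4R)-4-(4-acetoxy-3-methoxyphenyl)oxetan-2-one F3. The potassium salt of phenol 4 (KOtBu, THF, 0 °C) should then open the lactone at C4 by alkyl–oxygen cleavage with inversion. After mild acidification this gives acid 14, where the fallback returns to the route; step 8 is then not needed.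

Step 2. The three hydroxyls may be discriminated poorly, giving mixtures of mono-, bis- and tris-silyl ethers and of the two bis-silyl regioisomers. The fallback sets out from 1 and reverses the order of silylation and prenylation. Phloroglucinol is silylated with two equivalents of TBSCl/imidazole to the symmetric 3,5-bis(tert-butyldimethylsilyloxy)phenol F4, where only the degree of silylation has to be controlled. Its sodium salt (NaH, toluene) is then C-alkylated by prenyl bromide 2 at one of the two equivalent ortho carbons. The contact ion pair in the non-polar solvent favours ortho C-alkylation, and the para carbon is shielded by two silyloxy groups. The fallback returns to the route at 4.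

**Further compounds**

F1 | step 9 | (3S)-3-(4-acetoxy-3-methoxyphenyl)-3-[3,5-bis(tert-butyldimethylsilyloxy)-2-(3-methylbut-2-en-1-yl)phenoxy]propanoyl chloride | COc1cc([C@@H](Oc2cc(O[Si](C)(C)C(C)(C)C)cc(O[Si](C)(C)C(C)(C)C)c2CC=C(C)C)CC(=O)Cl)ccc1OC(C)=O
F2 | step 7 | (3R)-3-(4-acetoxy-3-methoxyphenyl)-3-hydroxypropanoic acid | COc1cc([C@H](O)CC(=O)O)ccc1OC(C)=O
F3 | step 7 | (4R)-4-(4-acetoxy-3-methoxyphenyl)oxetan-2-one | COc1cc([C@H]2CC(=O)O2)ccc1OC(C)=O
F4 | step 2 | 3,5-bis(tert-butyldimethylsilyloxy)phenol | Oc1cc(O[Si](C)(C)C(C)(C)C)cc(O[Si](C)(C)C(C)(C)C)c1
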